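**Assumption:** the side-chain carbinol in the given SMILES is (S), and genistein (bulk soy isoflavone) counts as a cheap commercial starting material.

## Retrosynthetic overview

1. Erycibenin A ⇐ its 7,4'-bis-silyl ether (fluoride) ⇐ the α-hydroxy ketone ArCH2–CO–CMe2OH; the only stereocentre comes from hydroxyl-directed asymmetric hydrogenation of that ketone.
2. Key disconnection C6–CH2: the A-ring C6–H of a 7,4'-bis-silylated genistein is joined to the α-keto cation +CH2–CO–CMe2OSiMe3. This cation is an enolonium species made from the silyl enol ether of 3-hydroxy-3-methylbutan-2-one and a hypervalent iodine reagent, so an arene carbon and an enolate carbon, both natively nucleophilic, are coupled.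
3. No ring is formed: the chromenone (A/C rings) and the B ring are bought intact as genistein; only selective 7,4'-silylation precedes the key step.

## Route

**Step 1**
Reactants: 1 genistein (5,7-dihydroxy-3-(4-hydroxyphenyl)-4H-chromen-4-one)
Product: 2 7,4'-bis-O-TBS-genistein (7-(tert-butyldimethylsilyloxy)-3-[4-(tert-butyldimethylsilyloxy)phenyl]-5-hydroxy-4H-chromen-4-one)
Conditions: TBSCl (2.2 eq), imidazole (4 eq), DMF, 0 °C → rt
Reagents that add atoms: tert-butyldimethylsilyl chloride (TBSCl), CC(C)(C)[Si](C)(C)Cl
Why: Selective phenol O-silylation; the 7- and 4'-OH are free and acidic, whereas the 5-OH is locked in a hydrogen bond to C4=O and is not silylated by two equivalents of silyl chloride.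

**Step 2**
Reactants: 3 3-hydroxy-3-methylbutan-2-one
Product: 4 3-methyl-2,3-bis(trimethylsilyloxy)but-1-ene
Conditions: TMSOTf (2.3 eq), Et3N (3 eq), CH2Cl2, 0 °C → rt; distil
Reagents that add atoms: trimethylsilyl triflate (TMSOTf), C[Si](C)(C)OS(=O)(=O)C(F)(F)F
Why: Silyl enol ether formation by soft enolisation; only the CH3 side can enolise (the other α-carbon is quaternary) and the tertiary OH is silylated in the same operation.

**Step 3 (key step)**
Reactants: 4 3-methyl-2,3-bis(trimethylsilyloxy)but-1-ene; 5 Koser's reagent, [hydroxy(tosyloxy)iodo]benzene; 2 7,4'-bis-O-TBS-genistein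
Product: 8 6-(3-hydroxy-3-methyl-2-oxobutyl)-7,4'-bis-O-TBS-genistein, via enolonium iodane 6 (not isolated), via tertiary TMS ether 7 (not isolated)
Conditions: 5 (1.3 eq), BF3·OEt2 (1.3 eq), CH2Cl2, −78 °C; 4 (1.4 eq), 10 min; then 2 (1.0 eq), −78 → −40 °C; aq. NaHCO3; then 10% aq. citric acid–THF, 0 °C
Reagents that add atoms: none
Why: Proposed new method: BF3-activated Koser's reagent exchanges with the silyl enol ether at −78 °C to give an iodine(III) enolate (enolonium 6) whose CH2 is now electrophilic; C-6 of 2 (ortho to the free, chelated 5-OH and to the 7-siloxy group, the position where 5-hydroxy-7-alkoxy(iso)flavones take electrophiles such as iodine) attacks it in a Friedel–Crafts-type step with loss of PhI and TsOH to give 7, and mild aqueous acid then frees the tertiary alcohol; the slight excess of 4 consumes all iodine(III) before the phenol is added; the closest known reaction type is the α-arylation and α-allylation of ketones through preformed enolonium species with indoles, pyrroles and allylsilanes.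

**Step 4**
Reactants: 8 6-(3-hydroxy-3-methyl-2-oxobutyl)-7,4'-bis-O-TBS-genistein
Product: 9 6-[(2S)-2,3-dihydroxy-3-methylbutyl]-7,4'-bis-O-TBS-genistein
Conditions: RuCl2[(S)-BINAP](dmf)n (2 mol %), H2 (50 atm), EtOH–CH2Cl2, 40 °C
Reagents that add atoms: none
Why: Noyori asymmetric hydrogenation of an α-hydroxy ketone; Ru binds the ketone and the tertiary OH in a five-membered chelate and (S)-BINAP delivers hydride to the face that gives the (S)-carbinol (the same facial rule that converts hydroxyacetone into (R)-propane-1,2-diol with (R)-BINAP), while the chromone C=O/C=C, the phenol and the aryl silyl ethers are not reduced by this chelation-dependent catalyst.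

**Step 5**
Reactants: 9 6-[(2S)-2,3-dihydroxy-3-methylbutyl]-7,4'-bis-O-TBS-genistein
Product: 10 erycibenin A
Conditions: KHF2 (3 eq), MeOH, rt
Reagents that add atoms: none
Why: Fluoride-mediated desilylation selective for phenolic silyl ethers under near-neutral conditions; neither the carbinol stereocentre nor the tertiary alcohol is touched.

## Compound list

1 | genistein | O=c1c(-c2ccc(O)cc2)coc2cc(O)cc(O)c12 | starting material
2 | 7,4'-bis-O-TBS-genistein | O=c1c(-c2ccc(O[Si](C)(C)C(C)(C)C)cc2)coc2cc(O[Si](C)(C)C(C)(C)C)cc(O)c12 | intermediate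
3 | 3-hydroxy-3-methylbutan-2-one | CC(=O)C(C)(C)O | starting material
4 | 3-methyl-2,3-bis(trimethylsilyloxy)but-1-ene | C=C(O[Si](C)(C)C)C(C)(C)O[Si](C)(C)C | intermediate
5 | Koser's reagent, [hydroxy(tosyloxy)iodo]benzene | O[I](OS(=O)(=O)c1ccc(C)cc1)c1ccccc1 | starting material
6 | enolonium species, drawn as the O-bound phenyl(tosyloxy)iodine(III) enolate of 3-methyl-3-(trimethylsilyloxy)butan-2-one | C=C(O[I](OS(=O)(=O)c1ccc(C)cc1)c1ccccc1)C(C)(C)O[Si](C)(C)C | intermediate (not isolated)
7 | 6-[3-methyl-2-oxo-3-(trimethylsilyloxy)butyl]-7,4'-bis-O-TBS-genistein | CC(C)(O[Si](C)(C)C)C(=O)Cc1c(O[Si](C)(C)C(C)(C)C)cc2occ(-c3ccc(O[Si](C)(C)C(C)(C)C)cc3)c(=O)c2c1O | intermediate (not isolated)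
8 | 6-(3-hydroxy-3-methyl-2-oxobutyl)-7,4'-bis-O-TBS-genistein | CC(C)(O)C(=O)Cc1c(O[Si](C)(C)C(C)(C)C)cc2occ(-c3ccc(O[Si](C)(C)C(C)(C)C)cc3)c(=O)c2c1O | intermediate
9 | 6-[(2S)-2,3-dihydroxy-3-methylbutyl]-7,4'-bis-O-TBS-genistein | CC(C)(O)[C@@H](O)Cc1c(O[Si](C)(C)C(C)(C)C)cc2occ(-c3ccc(O[Si](C)(C)C(C)(C)C)cc3)c(=O)c2c1O | intermediate
10 | erycibenin A, 6-[(2S)-2,3-dihydroxy-3-methylbutyl]-5,7-dihydroxy-3-(4-hydroxyphenyl)-4H-chromen-4-one | CC(C)(O)[C@@H](O)Cc1c(O)cc2occ(-c3ccc(O)cc3)c(=O)c2c1O | target

## Summary

Total step count: 5. Longest linear sequence: 4 steps (1 → 2 → 8 → 9 → 10, or equally 3 → 4 → 8 → 9 → 10).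

**Steps most likely to fail**

Step 3 is the greatest risk. The enolonium may attack C-8 instead of C-6, O-alkylate or oxidise the phenol, or the carbonyl-deactivated A ring may react too slowly. The fallback fixes the regiochemistry with a halide instead of relying on C–H attack. It sets out from 2: N-iodosuccinimide in DMF gives 6-iodo-7,4'-bis-O-TBS-genistein F1. F1 is then coupled with enol ether 4 through its tin enolate (Pd2(dba)3, P(t-Bu)3, Bu3SnF, toluene, 80 °C). This returns to the route at 7, which the citric acid treatment of step 3 converts into 8.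

Step 4 is the second risk. The ketone is flanked by a quaternary carbon, so rate or ee may be low, and hemiketal formation with the neighbouring phenol could interfere. The fallback replaces chelation control by steric control. It sets out from 7, isolated by leaving out the acid treatment of step 3, in which the tertiary oxygen is blocked. CBS reduction with (R)-Me-CBS and catecholborane (toluene, −78 → −40 °C) treats C(Me)2OSiMe3 as the large group and CH2Ar as the small one and gives 6-[(2S)-2-hydroxy-3-methyl-3-(trimethylsilyloxy)butyl]-7,4'-bis-O-TBS-genistein F2. Aqueous citric acid–THF removes the trimethylsilyl group and the fallback comes back at 9.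

Step 5 is the third risk, and the smallest. Fluoride or adventitious base could move a silyl group from O-7 to the side-chain secondary hydroxyl, or leave partially cleaved, air-sensitive phenolates. The fallback reverses the order of the last two operations. It sets out from 8: KHF2 in MeOH gives the free triphenol ketone 6-(3-hydroxy-3-methyl-2-oxobutyl)genistein F3, which has no secondary hydroxyl to accept a migrating silyl group. The phenol-tolerant Ru–(S)-BINAP hydrogenation is then run last and comes back at 10 directly.

## Further compounds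

F1 | step 3 | 6-iodo-7,4'-bis-O-TBS-genistein | Oc1c(I)c(O[Si](C)(C)C(C)(C)C)cc2occ(-c3ccc(O[Si](C)(C)C(C)(C)C)cc3)c(=O)c12
F2 | step 4 | 6-[(2S)-2-hydroxy-3-methyl-3-(trimethylsilyloxy)butyl]-7,4'-bis-O-TBS-genistein | CC(C)(O[Si](C)(C)C)[C@@H](O)Cc1c(O[Si](C)(C)C(C)(C)C)cc2occ(-c3ccc(O[Si](C)(C)C(C)(C)C)cc3)c(=O)c2c1O
F3 | step 5 | 6-(3-hydroxy-3-methyl-2-oxobutyl)genistein | CC(C)(O)C(=O)Cc1c(O)cc2occ(-c3ccc(O)cc3)c(=O)c2c1O
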